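(The data were computed with constants of no real substance, and the scatter is random.)

Time was the first thing I checked, and it bought little: the red run gained 2.2 percentage points of target in its last 2.00 min, barely more than the 1.8 % of its first 0.333 min. The charge that differed between these flasks was the second substrate.

| setting | violet | red | autumn | dawn |
|---|---|---|---|---|
| starting material | 0.089 M | 0.089 M | 0.089 M | 0.089 M |
| partner | 0.0712 M | 0.0712 M | 0.0712 M | 0.0712 M |
| second substrate | 0.049 M | 0.20 M | 0.270 M | 0.0890 M |
| remark | run made earlier | run made earlier |  |  |
| time |  |  | 6.0 min | 6.0 min |

- violet (time / min: starting material / %, target / %): 0.333: 97.3, 2.3; 0.667: 95.7, 4.7; 1.33: 93.0, 7.9; 2.00: 89.5, 10.0; 4.00: 85.0, 14.8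
- red (time / min: starting material / %, target / %): 0.333: 97.2, 1.8; 0.667: 95.4, 3.2; 1.33: 93.5, 6.0; 2.00: 91.2, 8.3; 4.00: 90.4, 10.5

(each reading ± 0.5 percentage points)

1. which of these there is most of at the end, counted by the starting material in it, autumn (target / starting material)
2. which of these there is most of at the end, counted by the starting material in it, dawn (target / starting material)
3. amount of the one of these that there is most of at the end, in percent of the starting material charged, autumn
4. amount of the one of these that there is most of at the end, in percent of the starting material charged, dawn

My bench rule was the statistical one. Partner, the limiting reagent at 0.800 equivalents, is shared between starting material and second substrate by concentration. That is the zero of the scale, and dawn sits on it: with c second substrate equal to c starting material, the target gets half of the partner, or 40.0 % of the starting material. Held against the runs, the rule broke. It wanted violet over red by a ratio of 2.09, and the last readings gave 1.41. It also put violet at 51.6 %, against 14.8 % read.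

So I kept the shape and let the runs set the scale. Those two readings gave 0.320 M: this is the suppression concentration, the c second substrate that brings the target down to half of what it is without any. On the statistical scale it would equal 0.089 M; it is a loose reading, with 0.5 points of scatter on each value. Scaling from red, I reckoned target at 9.25 % in autumn and 13.4 % in dawn. Violet's last balance was 99.8 %, so I took starting material as the complement: 90.8 % and 86.6 %.

The forecast named starting material for autumn at 88.5 % and starting material for dawn at 83.5 %, both lower than mine, and it read the slowing as “saturable inhibition”.

The flasks gave starting material at 90.9 % in autumn and starting material at 85.6 % in dawn.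

    starting material + partner → target (k = 1.14 M⁻¹ min⁻¹)
    second substrate + partner → second product (k = 2.07 M⁻¹ min⁻¹)
    partner → decomposed reagent (k = 0.237 min⁻¹)

In autumn, free partner at the end was 0.74 % of its charge, less than the 91 % of starting material left. Autumn's 9.07 % of target, carried by the suppression concentration to the neighbour flask with 0.68 M of second substrate, gives 5.35 %; that neighbour flask held 4.71 %.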